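## The problem

Target 33 is a trimeric acylphloroglucinol. Ring A is a fully substituted butanoylphloroglucinol, joined through two CH2 bridges (at C3 and C5) to two dearomatised acylfilicinic acid rings: ring B carries acetyl, ring C propanoyl. There is no stereocentre (the quaternary carbons carry two methyls), so the task is constitutional: three different acyl groups in their places and two nearly identical wings kept apart. Ring A has a mirror plane through C1 and C4, so either wing may sit on either bridge; they must still be introduced one after the other, otherwise a statistical mixture of homologues results. The enolised β-triketones are acidic and chelating. The ArCH2–C bridges, flanked by free hydroxyls, are cleaved and exchanged through quinone methides under acid, Lewis acid or base, and can cyclodehydrate to xanthenes. A late Friedel–Crafts acylation of the assembled skeleton is therefore unattractive. The enabling feature is that the butanoyl carbon C1 and the hydroxyl carbon C6 are neighbours on ring A, with an oxygen on C2 and a CH2 arm on C5. An aryne C1≡C6 can take up both groups from butanoic acid, and the C2 oxygen decides which goes where.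

## Retrosynthesis

**Unmasking (33 ⇒ 32 ⇒ 31).** No skeletal bond is cut. Each acylfilicinic acid wing is traced to an isoxazole-fused methyl enol ether: the N–O bond stands for the acyl C=O / ring C–O pair, the methyl ether for the remaining enol, and benzyl ethers for two ring A hydroxyls. The masked wings are neutral and non-chelating. The isoxazole is fused so that its oxygen sits on the ring carbon next to the bridge carbon (C7a), which leaves the bridge carbon flanked only by the isoxazole oxygen and a methoxy group; the one wing ketone lies on the far side. The forward reaction needs hydrogenolysis (benzyl, N–O) to 32, then hydrolysis of two enaminones and two enol ethers without bridge exchange.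

**Key cut (31 ⇒ 28 + 29).** The C1–C(=O) and C6–O bonds are cut together, giving the 2-(trimethylsilyl)aryl triflate 28 and butanoic acid 29. The neighbouring cuts are worse: C1–acyl alone means Friedel–Crafts or Fries chemistry with Lewis acid, and an aryllithium at C1 would not tolerate the wing ketones. The forward step must place oxygen on C6 and acyl on C1 and must beat protonation of the aryl anion.

**Bridge bonds (28 ⇒ 26 + 12; 24 ⇒ 21 + 6).** Each bridge is cut between CH2 and the wing sp2 carbon C7, giving benzylic chlorides on ring A and alkenyl bromides 6 and 12 for Negishi coupling. Cutting Ar–CH2 instead would need an aryl metal on a hexasubstituted ring and a wing–CH2 electrophile that is not readily made. The classical condensation of an enolised dione with formaldehyde and a phenol needs free acidic partners, is where bridge scrambling starts, and would leave the wing enol to be etherified with uncertain regiochemistry. The coupling must pick the alkenyl C–Br over the aryl C–OTf.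

**Silyl triflate and arm differentiation (26, 21 ⇒ 20 ⇒ 17).** The two chloromethyl arms are traced to a CH2NMe2 group and a CH2OSiMe3 group. Both survive butyllithium and are activated by different reagents (chloroformate; mesyl chloride after desilylation). The C1–Si bond comes from the C6–O–Si bond of bromophenol 17 by retro-Brook shift. This is placed before the wings because their ketones would not survive butyllithium. It is placed after all ring C–C bonds because an arylsilane on so electron-rich a ring suffers ipso attack by electrophiles.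

**Ring A substitution (17 ⇒ 16 ⇒ 15 ⇒ 14 ⇒ 13).** Three electrophilic substitutions on commercial 3,5-bis(benzyloxy)phenol 13: formyl para to the hydroxyl (the future C3 arm), then bromine and aminomethyl at the two ortho positions. After the first step the remaining positions are equivalent, so no regiochemical question is left.

**Wings (6 ⇒ 5 ⇒ 4 ⇒ 3 ⇒ 1; 12 ⇒ 11 ⇒ 10 ⇒ 9 ⇒ 7).** The wing carbocycle is cut at C4–C5 (acylation of an isobutyrate enolate by the isoxazole acid chloride) and at C6–C7 (Claisen closure of the lateral 5-methyl anion onto the ester). Condensing hydroxylamine with an acylfilicinic acid made from an acylphloroglucinol was considered and set aside: both the direction of isoxazole closure and the site of O-methylation would be ambiguous. Here the isoxazole is bought (acids 1 and 7), each bond formation has one possible outcome, and only the C6 ketone of diones 4 and 10 can enolise, so one enol ether results.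

## Roads not taken

Alternative 1: Ring A itself would be built by Danheiser benzannulation. A cyclobutenone supplies four ring carbons and a silyl ynol ether two, each bringing one protected hydroxymethyl arm; heating would give phenol A1. The merit is that one reagent-free step tells apart all three oxygens (OH, OBn, OSi) and both arms (MOM and PMB ethers), with regiochemistry fixed by the mechanism. That arm differentiation is cleaner than the amine / silyl ether pair of 20. The weak points: the ring made is an ordinary phloroglucinol that can be bought, both partners need several steps each, and A1 still lacks the butanoyl group and both wings, so late acylation and bridge formation remain unsolved. The chosen plan offers in return three steps from a commercial arene to differentiated arms and a neutral way to bring in the acyl group last.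

Alternative 2: Two C–C bonds in each wing would be cut. A ring A intermediate with two different 1,3-diketone side chains, as its bis(silyl dienol ether), would be annulated twice with A3 (2,2-dimethylpropanedioyl dichloride) to give A2, the tri-O-benzyl trimer without the butanoyl group. Merits: the wings are built on the core, so no wing–core coupling and no masking are needed, and the wings appear in their final oxidation state. Its end game (debenzylation only) is better than the enaminone hydrolysis of the chosen plan. Weak points: such dienes tend to react with malonyl chlorides at oxygen and give pyranones, and two closures on one molecule compound this. The two homologous side chains must still be attached separately. A2 then needs the butanoyl group on the last ring A carbon with acidic wings free, which is the Friedel–Crafts situation in which bridges scramble. The chosen plan offers in return known reaction types for every C–C bond and acyl introduction without Lewis acid.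

Alternative 3: Ring A would be cut at C1–C2 and C5–C6. A 1-methoxy-1,3-bis(silyloxy)diene bearing both arm precursors would add to ynone A5 (1-(benzyloxy)hex-1-yn-3-one) and aromatise by loss of methanol to give A4. The merit is considerable: the butanoyl group is in place from the start, so no late acylation, no aryne and no silyl triflate are needed, and the arms are orthogonal. On acyl placement and ring A step count this road is better. Weak points: the tetrasubstituted diene with two different CH2OR groups is demanding to make, and both bridges must then be forged on a free acylphloroglucinol, where benzylic cations and quinone methides ortho to hydroxyl invite the exchange chemistry that must be avoided; PMB and MOM removal also needs acid. The chosen plan offers in return that the bridges are made on an electron-poor aryl triflate, where benzylic chlorides are well behaved, and that the acyl group enters afterwards.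

Key step: step 18

Remark on the chemistry: the amino-alkylidene C=C bonds of the enaminones (32, F9) are push–pull bonds that equilibrate between both hydrogen-bonded geometries and are written without E/Z descriptors; the target has no stereocentre.

## Steps

Step 1
Reactants: 1 3-ethyl-5-methyl-1,2-oxazole-4-carboxylic acid
Product: 3 methyl 3-(3-ethyl-5-methyl-1,2-oxazol-4-yl)-2,2-dimethyl-3-oxopropanoate, via acid chloride 2 (not isolated)
Conditions: (COCl)2, cat. DMF, CH2Cl2, 0 °C → rt, evaporate; LiN(i-Pr)2, methyl 2-methylpropanoate, THF, −78 °C, then 2, −78 → 0 °C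
Reagents that add atoms: methyl 2-methylpropanoate, COC(=O)C(C)C
Why: Acid chloride formation followed by C-acylation of an ester lithium enolate (crossed Claisen-type acylation); the product has no hydrogen between its carbonyls, so it neither quenches the enolate nor is acylated twice.

Step 2
Reactants: 3 methyl 3-(3-ethyl-5-methyl-1,2-oxazol-4-yl)-2,2-dimethyl-3-oxopropanoate
Product: 4 3-ethyl-5,5-dimethyl-1,2-benzoxazole-4,6(5H,7H)-dione
Conditions: LiN(SiMe3)2 (2.2 equiv), THF, −78 → 0 °C; aq. NH4Cl
Reagents that add atoms: none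
Why: The 5-methyl group is vinylogous to the C4 ketone and is the most acidic site (lateral metalation of a 5-methylisoxazole); its anion closes the six-membered ring onto the ester in an intramolecular Claisen (Dieckmann-type) condensation. The second equivalent of base deprotonates C7 of the product and shields the non-enolisable 1,3-dione from retro-Claisen attack by methoxide.

Step 3
Reactants: 4 3-ethyl-5,5-dimethyl-1,2-benzoxazole-4,6(5H,7H)-dione
Product: 5 3-ethyl-6-methoxy-5,5-dimethyl-1,2-benzoxazol-4(5H)-one
Conditions: HC(OMe)3, cat. TsOH, MeOH, 60 °C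
Reagents that add atoms: trimethyl orthoformate, COC(OC)OC
Why: Acid-catalysed enol ether formation through the dimethyl ketal; only the C6 ketone has α-hydrogens (at C7), the C4 ketone lies between a quaternary carbon and the isoxazole, so one enol ether, conjugated with the heterocycle, can form.

Step 4
Reactants: 5 3-ethyl-6-methoxy-5,5-dimethyl-1,2-benzoxazol-4(5H)-one
Product: 6 7-bromo-3-ethyl-6-methoxy-5,5-dimethyl-1,2-benzoxazol-4(5H)-one
Conditions: NBS, MeCN, 0 °C → rt, dark
Reagents that add atoms: N-bromosuccinimide, O=C1CCC(=O)N1Br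
Why: Electrophilic bromination of the enol ether at its nucleophilic β-carbon C7, followed by loss of the C7 proton; no other position is enolisable or electron-rich.

Step 5
Reactants: 7 3,5-dimethyl-1,2-oxazole-4-carboxylic acid
Product: 9 methyl 3-(3,5-dimethyl-1,2-oxazol-4-yl)-2,2-dimethyl-3-oxopropanoate, via acid chloride 8 (not isolated)
Conditions: (COCl)2, cat. DMF, CH2Cl2, 0 °C → rt, evaporate; LiN(i-Pr)2, methyl 2-methylpropanoate, THF, −78 °C, then 8, −78 → 0 °C
Reagents that add atoms: methyl 2-methylpropanoate, COC(=O)C(C)C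
Why: Same crossed Claisen-type acylation as step 1.

Step 6
Reactants: 9 methyl 3-(3,5-dimethyl-1,2-oxazol-4-yl)-2,2-dimethyl-3-oxopropanoate
Product: 10 3,5,5-trimethyl-1,2-benzoxazole-4,6(5H,7H)-dione
Conditions: LiN(SiMe3)2 (2.2 equiv), THF, −78 → 0 °C; aq. NH4Cl
Reagents that add atoms: none
Why: Same lateral deprotonation and Dieckmann-type closure as step 2; the 3-methyl group is not vinylogous to the ketone and stays untouched.

Step 7
Reactants: 10 3,5,5-trimethyl-1,2-benzoxazole-4,6(5H,7H)-dione
Product: 11 6-methoxy-3,5,5-trimethyl-1,2-benzoxazol-4(5H)-one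
Conditions: HC(OMe)3, cat. TsOH, MeOH, 60 °C
Reagents that add atoms: trimethyl orthoformate, COC(OC)OC
Why: Same regiospecific enol ether formation as step 3.

Step 8
Reactants: 11 6-methoxy-3,5,5-trimethyl-1,2-benzoxazol-4(5H)-one
Product: 12 7-bromo-6-methoxy-3,5,5-trimethyl-1,2-benzoxazol-4(5H)-one
Conditions: NBS, MeCN, 0 °C → rt, dark
Reagents that add atoms: N-bromosuccinimide, O=C1CCC(=O)N1Br
Why: Same enol ether bromination as step 4.

Step 9
Reactants: 13 3,5-bis(benzyloxy)phenol
Product: 14 2,6-bis(benzyloxy)-4-hydroxybenzaldehyde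
Conditions: POCl3, DMF, MeCN, 0 °C → rt; aq. NaOAc
Reagents that add atoms: N,N-dimethylformamide, CN(C)C=O; water, O
Why: Vilsmeier–Haack formylation; 3,5-dialkoxyphenols are attacked mainly para to the free hydroxyl, and the minor ortho aldehyde should be removable by crystallisation or chromatography.

Step 10
Reactants: 14 2,6-bis(benzyloxy)-4-hydroxybenzaldehyde
Product: 15 2,6-bis(benzyloxy)-3-bromo-4-hydroxybenzaldehyde
Conditions: NBS (1.0 equiv), CH2Cl2, −20 → 0 °C
Reagents that add atoms: N-bromosuccinimide, O=C1CCC(=O)N1Br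
Why: Electrophilic aromatic bromination ortho to the phenol; the two free positions are equivalent, and the aldehyde and the first bromine slow a second substitution.

Step 11
Reactants: 15 2,6-bis(benzyloxy)-3-bromo-4-hydroxybenzaldehyde
Product: 16 2,6-bis(benzyloxy)-3-bromo-5-[(dimethylamino)methyl]-4-hydroxybenzaldehyde
Conditions: CH2=NMe2+ I−, Et3N, CH2Cl2, 0 °C → rt
Reagents that add atoms: dimethyl(methylidene)ammonium iodide, C[N+](C)=C.[I-]
Why: Mannich reaction of the phenol with a preformed iminium salt at the only free ring position, which is ortho to the hydroxyl and activated by both benzyloxy groups.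

Step 12
Reactants: 16 2,6-bis(benzyloxy)-3-bromo-5-[(dimethylamino)methyl]-4-hydroxybenzaldehyde
Product: 17 3,5-bis(benzyloxy)-2-bromo-6-[(dimethylamino)methyl]-4-(hydroxymethyl)phenol
Conditions: NaBH4, MeOH/THF, 0 °C; basic work-up, used without storage
Reagents that add atoms: none
Why: Borohydride reduction of the aldehyde; bromide and benzyl ethers are inert, and the electron-rich 4-hydroxybenzyl alcohol is kept basic to avoid quinone-methide formation.

Step 13
Reactants: 17 3,5-bis(benzyloxy)-2-bromo-6-[(dimethylamino)methyl]-4-(hydroxymethyl)phenol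
Product: 20 3,5-bis(benzyloxy)-2-[(dimethylamino)methyl]-6-(trimethylsilyl)-4-{[(trimethylsilyl)oxy]methyl}phenyl trifluoromethanesulfonate, via bis(trimethylsilyl) ether 18 (not isolated), via lithium silylphenolate 19 (not isolated)
Conditions: (Me3Si)2NH, cat. Me3SiCl, THF, 40 °C, evaporate; n-BuLi, THF, −78 → −20 °C; PhNTf2, −78 °C → rt; aq. NaHCO3, filtration through Et3N-treated silica
Reagents that add atoms: hexamethyldisilazane, C[Si](C)(C)N[Si](C)(C)C; N-phenylbis(trifluoromethanesulfonimide), O=S(=O)(N(c1ccccc1)S(=O)(=O)C(F)(F)F)C(F)(F)F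
Why: O-Silylation, bromine–lithium exchange, anionic 1,3 O→C silyl shift (retro-Brook rearrangement) and triflation of the phenolate, the standard route to 2-silylaryl triflates. Exchange at −78 °C outruns metalation of the benzyl ethers, the amine and the alkyl silyl ether are inert, and PhNTf2 is used because it leaves the tertiary amine alone.

Step 14
Reactants: 20 3,5-bis(benzyloxy)-2-[(dimethylamino)methyl]-6-(trimethylsilyl)-4-{[(trimethylsilyl)oxy]methyl}phenyl trifluoromethanesulfonate
Product: 21 3,5-bis(benzyloxy)-2-(chloromethyl)-6-(trimethylsilyl)-4-{[(trimethylsilyl)oxy]methyl}phenyl trifluoromethanesulfonate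
Conditions: ClCO2Et, CH2Cl2, 0 °C → rt
Reagents that add atoms: ethyl chloroformate, CCOC(Cl)=O
Why: von Braun-type dealkylation: N-acylation, then chloride displaces the carbamate at the benzylic carbon in preference to methyl; no acid is released, so the silyl ether, arylsilane and triflate persist.

Step 15
Reactants: 21 3,5-bis(benzyloxy)-2-(chloromethyl)-6-(trimethylsilyl)-4-{[(trimethylsilyl)oxy]methyl}phenyl trifluoromethanesulfonate; 6 7-bromo-3-ethyl-6-methoxy-5,5-dimethyl-1,2-benzoxazol-4(5H)-one
Product: 24 3,5-bis(benzyloxy)-2-[(3-ethyl-6-methoxy-5,5-dimethyl-4-oxo-4,5-dihydro-1,2-benzoxazol-7-yl)methyl]-4-(hydroxymethyl)-6-(trimethylsilyl)phenyl trifluoromethanesulfonate, via benzylzinc chloride 22 (not isolated), via coupled silyl ether 23 (not isolated)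
Conditions: Zn dust, LiCl, THF, 25 °C; then 6, Pd[P(t-Bu)3]2 (cat.), THF/NMP, 25–40 °C; citric acid, MeOH/H2O work-up
Reagents that add atoms: none
Why: LiCl-assisted zinc insertion into the benzylic chloride and Negishi coupling with the alkenyl bromide. Zerovalent palladium with P(t-Bu)3 inserts into C–Br in preference to the aryl C–OTf, which is also shielded by two ortho substituents. The organozinc tolerates the hindered ketone and the isoxazole, and mild acid in the work-up removes the alkyl silyl ether.

Step 16
Reactants: 24 3,5-bis(benzyloxy)-2-[(3-ethyl-6-methoxy-5,5-dimethyl-4-oxo-4,5-dihydro-1,2-benzoxazol-7-yl)methyl]-4-(hydroxymethyl)-6-(trimethylsilyl)phenyl trifluoromethanesulfonate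
Product: 26 3,5-bis(benzyloxy)-4-(chloromethyl)-2-[(3-ethyl-6-methoxy-5,5-dimethyl-4-oxo-4,5-dihydro-1,2-benzoxazol-7-yl)methyl]-6-(trimethylsilyl)phenyl trifluoromethanesulfonate, via methanesulfonate 25 (not isolated)
Conditions: MsCl, LiCl, 2,4,6-collidine, DMF, 0 °C
Reagents that add atoms: lithium chloride, [Li+].[Cl-]
Why: Mesylation and chloride displacement in one flask under buffered conditions; the arylsilane and the enol ether see no acid, and chloride does not attack silicon.

Step 17
Reactants: 26 3,5-bis(benzyloxy)-4-(chloromethyl)-2-[(3-ethyl-6-methoxy-5,5-dimethyl-4-oxo-4,5-dihydro-1,2-benzoxazol-7-yl)methyl]-6-(trimethylsilyl)phenyl trifluoromethanesulfonate; 12 7-bromo-6-methoxy-3,5,5-trimethyl-1,2-benzoxazol-4(5H)-one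
Product: 28 3,5-bis(benzyloxy)-2-[(3-ethyl-6-methoxy-5,5-dimethyl-4-oxo-4,5-dihydro-1,2-benzoxazol-7-yl)methyl]-4-[(6-methoxy-3,5,5-trimethyl-4-oxo-4,5-dihydro-1,2-benzoxazol-7-yl)methyl]-6-(trimethylsilyl)phenyl trifluoromethanesulfonate, via benzylzinc chloride 27 (not isolated)
Conditions: Zn dust, LiCl, THF, 25 °C; then 12, Pd[P(t-Bu)3]2 (cat.), THF/NMP, 25–40 °C
Reagents that add atoms: none
Why: Second Negishi coupling, as in step 15; the first wing carries nothing that reacts with zinc or the organozinc.

Step 18
Reactants: 28 3,5-bis(benzyloxy)-2-[(3-ethyl-6-methoxy-5,5-dimethyl-4-oxo-4,5-dihydro-1,2-benzoxazol-7-yl)methyl]-4-[(6-methoxy-3,5,5-trimethyl-4-oxo-4,5-dihydro-1,2-benzoxazol-7-yl)methyl]-6-(trimethylsilyl)phenyl trifluoromethanesulfonate; 29 butanoic acid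
Product: 31 1-[2,4-bis(benzyloxy)-5-[(3-ethyl-6-methoxy-5,5-dimethyl-4-oxo-4,5-dihydro-1,2-benzoxazol-7-yl)methyl]-6-hydroxy-3-[(6-methoxy-3,5,5-trimethyl-4-oxo-4,5-dihydro-1,2-benzoxazol-7-yl)methyl]phenyl]butan-1-one, via aryne 30 (not isolated)
Conditions: CsF (5 equiv), butanoic acid (1.5 equiv), THF, 125 °C, sealed tube
Reagents that add atoms: none
Why: Fluoride attacks silicon of 28 and the aryl anion expels triflate, giving aryne 30. Butanoate, formed from 29 and CsF, adds through oxygen to C6, the aryne carbon remote from the C2 benzyloxy group, because the aryl anion then develops at C1 next to that inductively withdrawing oxygen, as is usual for 3-alkoxyarynes. The C1 anion attacks the carbonyl of the new aryl ester through a four-membered alkoxide that opens to the C1 ketone and the C6 phenolate; the closest known reaction type is the insertion of arynes into the C–O bond of carboxylic acids at high temperature to give ortho-hydroxyaryl ketones. No ring is retained and no stereocentre is formed. The step needs oxygen at C6 and acyl at C1, and the alkoxy bias should outweigh the weaker steric bias of the C5 methylene arm, which points the other way. Heat and excess CsF keep free acid low, so acyl transfer within the ion pair is favoured over protonation to the aryl butanoate. Within reach of C6 the adjacent wing offers only the isoxazole ring oxygen and an enol-ether oxygen, both poor nucleophiles, and its ketone lies on the far side of the ring. The medium is neutral and free of Lewis acid, so the methylene bridges are not put at risk.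

Step 19
Reactants: 31 1-[2,4-bis(benzyloxy)-5-[(3-ethyl-6-methoxy-5,5-dimethyl-4-oxo-4,5-dihydro-1,2-benzoxazol-7-yl)methyl]-6-hydroxy-3-[(6-methoxy-3,5,5-trimethyl-4-oxo-4,5-dihydro-1,2-benzoxazol-7-yl)methyl]phenyl]butan-1-one
Product: 32 1-[3-{[5-(1-aminoethylidene)-2-methoxy-3,3-dimethyl-4,6-dioxocyclohex-1-en-1-yl]methyl}-5-{[5-(1-aminopropylidene)-2-methoxy-3,3-dimethyl-4,6-dioxocyclohex-1-en-1-yl]methyl}-2,4,6-trihydroxyphenyl]butan-1-one
Conditions: H2 (1 atm), Pd/C, EtOAc/EtOH, rt
Reagents that add atoms: none
Why: Hydrogenolysis of both benzyl ethers and both isoxazole N–O bonds; the resulting enaminones and the chelated aryl ketone resist further hydrogenation under neutral conditions.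

Step 20
Reactants: 32 1-[3-{[5-(1-aminoethylidene)-2-methoxy-3,3-dimethyl-4,6-dioxocyclohex-1-en-1-yl]methyl}-5-{[5-(1-aminopropylidene)-2-methoxy-3,3-dimethyl-4,6-dioxocyclohex-1-en-1-yl]methyl}-2,4,6-trihydroxyphenyl]butan-1-one
Product: 33 1-[3-[(5-acetyl-2,4-dihydroxy-3,3-dimethyl-6-oxocyclohexa-1,4-dien-1-yl)methyl]-5-[(2,4-dihydroxy-3,3-dimethyl-6-oxo-5-propanoylcyclohexa-1,4-dien-1-yl)methyl]-2,4,6-trihydroxyphenyl]butan-1-one
Conditions: 2 M HCl, THF/H2O, 50 °C
Reagents that add atoms: water, O
Why: Acid hydrolysis of the two vinylogous methyl esters and the two amino-alkylidene diketones (enamine hydrolysis) should release both enolised β-triketones; dilute acid at moderate temperature is chosen to stay below the threshold for bridge exchange.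

## Compound list

1 | 3-ethyl-5-methyl-1,2-oxazole-4-carboxylic acid | CCc1noc(C)c1C(O)=O | starting material
2 | 3-ethyl-5-methyl-1,2-oxazole-4-carbonyl chloride | CCc1noc(C)c1C(Cl)=O | intermediate (not isolated)
3 | methyl 3-(3-ethyl-5-methyl-1,2-oxazol-4-yl)-2,2-dimethyl-3-oxopropanoate | CCc1noc(C)c1C(=O)C(C)(C)C(=O)OC | intermediate
4 | 3-ethyl-5,5-dimethyl-1,2-benzoxazole-4,6(5H,7H)-dione | CCc1noc2CC(=O)C(C)(C)C(=O)c12 | intermediate
5 | 3-ethyl-6-methoxy-5,5-dimethyl-1,2-benzoxazol-4(5H)-one | CCc1noc2C=C(OC)C(C)(C)C(=O)c12 | intermediate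
6 | 7-bromo-3-ethyl-6-methoxy-5,5-dimethyl-1,2-benzoxazol-4(5H)-one | CCc1noc2C(Br)=C(OC)C(C)(C)C(=O)c12 | intermediate
7 | 3,5-dimethyl-1,2-oxazole-4-carboxylic acid | Cc1noc(C)c1C(O)=O | starting material
8 | 3,5-dimethyl-1,2-oxazole-4-carbonyl chloride | Cc1noc(C)c1C(Cl)=O | intermediate (not isolated)
9 | methyl 3-(3,5-dimethyl-1,2-oxazol-4-yl)-2,2-dimethyl-3-oxopropanoate | Cc1noc(C)c1C(=O)C(C)(C)C(=O)OC | intermediate
10 | 3,5,5-trimethyl-1,2-benzoxazole-4,6(5H,7H)-dione | Cc1noc2CC(=O)C(C)(C)C(=O)c12 | intermediate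
11 | 6-methoxy-3,5,5-trimethyl-1,2-benzoxazol-4(5H)-one | Cc1noc2C=C(OC)C(C)(C)C(=O)c12 | intermediate
12 | 7-bromo-6-methoxy-3,5,5-trimethyl-1,2-benzoxazol-4(5H)-one | Cc1noc2C(Br)=C(OC)C(C)(C)C(=O)c12 | intermediate
13 | 3,5-bis(benzyloxy)phenol | Oc1cc(OCc2ccccc2)cc(OCc2ccccc2)c1 | starting material
14 | 2,6-bis(benzyloxy)-4-hydroxybenzaldehyde | Oc1cc(OCc2ccccc2)c(C=O)c(OCc2ccccc2)c1 | intermediate
15 | 2,6-bis(benzyloxy)-3-bromo-4-hydroxybenzaldehyde | Oc1cc(OCc2ccccc2)c(C=O)c(OCc2ccccc2)c1Br | intermediate
16 | 2,6-bis(benzyloxy)-3-bromo-5-[(dimethylamino)methyl]-4-hydroxybenzaldehyde | Oc1c(CN(C)C)c(OCc2ccccc2)c(C=O)c(OCc2ccccc2)c1Br | intermediate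
17 | 3,5-bis(benzyloxy)-2-bromo-6-[(dimethylamino)methyl]-4-(hydroxymethyl)phenol | Oc1c(CN(C)C)c(OCc2ccccc2)c(CO)c(OCc2ccccc2)c1Br | intermediate
18 | [3,5-bis(benzyloxy)-2-bromo-6-[(dimethylamino)methyl]-4-{[(trimethylsilyl)oxy]methyl}phenoxy]trimethylsilane | C[Si](C)(C)Oc1c(CN(C)C)c(OCc2ccccc2)c(CO[Si](C)(C)C)c(OCc2ccccc2)c1Br | intermediate (not isolated)
19 | lithium 3,5-bis(benzyloxy)-2-[(dimethylamino)methyl]-6-(trimethylsilyl)-4-{[(trimethylsilyl)oxy]methyl}phenolate | [Li+].[O-]c1c(CN(C)C)c(OCc2ccccc2)c(CO[Si](C)(C)C)c(OCc2ccccc2)c1[Si](C)(C)C | intermediate (not isolated)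
20 | 3,5-bis(benzyloxy)-2-[(dimethylamino)methyl]-6-(trimethylsilyl)-4-{[(trimethylsilyl)oxy]methyl}phenyl trifluoromethanesulfonate | FC(F)(F)S(=O)(=O)Oc1c(CN(C)C)c(OCc2ccccc2)c(CO[Si](C)(C)C)c(OCc2ccccc2)c1[Si](C)(C)C | intermediate
21 | 3,5-bis(benzyloxy)-2-(chloromethyl)-6-(trimethylsilyl)-4-{[(trimethylsilyl)oxy]methyl}phenyl trifluoromethanesulfonate | FC(F)(F)S(=O)(=O)Oc1c(CCl)c(OCc2ccccc2)c(CO[Si](C)(C)C)c(OCc2ccccc2)c1[Si](C)(C)C | intermediate
22 | [2,4-bis(benzyloxy)-6-{[(trifluoromethyl)sulfonyl]oxy}-5-(trimethylsilyl)-3-{[(trimethylsilyl)oxy]methyl}phenyl]methylzinc chloride | FC(F)(F)S(=O)(=O)Oc1c(C[Zn]Cl)c(OCc2ccccc2)c(CO[Si](C)(C)C)c(OCc2ccccc2)c1[Si](C)(C)C | intermediate (not isolated)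
23 | 3,5-bis(benzyloxy)-2-[(3-ethyl-6-methoxy-5,5-dimethyl-4-oxo-4,5-dihydro-1,2-benzoxazol-7-yl)methyl]-6-(trimethylsilyl)-4-{[(trimethylsilyl)oxy]methyl}phenyl trifluoromethanesulfonate | FC(F)(F)S(=O)(=O)Oc1c(CC2=C(OC)C(C)(C)C(=O)c3c(CC)noc32)c(OCc2ccccc2)c(CO[Si](C)(C)C)c(OCc2ccccc2)c1[Si](C)(C)C | intermediate (not isolated)
24 | 3,5-bis(benzyloxy)-2-[(3-ethyl-6-methoxy-5,5-dimethyl-4-oxo-4,5-dihydro-1,2-benzoxazol-7-yl)methyl]-4-(hydroxymethyl)-6-(trimethylsilyl)phenyl trifluoromethanesulfonate | FC(F)(F)S(=O)(=O)Oc1c(CC2=C(OC)C(C)(C)C(=O)c3c(CC)noc32)c(OCc2ccccc2)c(CO)c(OCc2ccccc2)c1[Si](C)(C)C | intermediate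
25 | 3,5-bis(benzyloxy)-2-[(3-ethyl-6-methoxy-5,5-dimethyl-4-oxo-4,5-dihydro-1,2-benzoxazol-7-yl)methyl]-4-{[(methanesulfonyl)oxy]methyl}-6-(trimethylsilyl)phenyl trifluoromethanesulfonate | FC(F)(F)S(=O)(=O)Oc1c(CC2=C(OC)C(C)(C)C(=O)c3c(CC)noc32)c(OCc2ccccc2)c(COS(C)(=O)=O)c(OCc2ccccc2)c1[Si](C)(C)C | intermediate (not isolated)
26 | 3,5-bis(benzyloxy)-4-(chloromethyl)-2-[(3-ethyl-6-methoxy-5,5-dimethyl-4-oxo-4,5-dihydro-1,2-benzoxazol-7-yl)methyl]-6-(trimethylsilyl)phenyl trifluoromethanesulfonate | FC(F)(F)S(=O)(=O)Oc1c(CC2=C(OC)C(C)(C)C(=O)c3c(CC)noc32)c(OCc2ccccc2)c(CCl)c(OCc2ccccc2)c1[Si](C)(C)C | intermediate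
27 | [2,6-bis(benzyloxy)-3-[(3-ethyl-6-methoxy-5,5-dimethyl-4-oxo-4,5-dihydro-1,2-benzoxazol-7-yl)methyl]-4-{[(trifluoromethyl)sulfonyl]oxy}-5-(trimethylsilyl)phenyl]methylzinc chloride | FC(F)(F)S(=O)(=O)Oc1c(CC2=C(OC)C(C)(C)C(=O)c3c(CC)noc32)c(OCc2ccccc2)c(C[Zn]Cl)c(OCc2ccccc2)c1[Si](C)(C)C | intermediate (not isolated)
28 | 3,5-bis(benzyloxy)-2-[(3-ethyl-6-methoxy-5,5-dimethyl-4-oxo-4,5-dihydro-1,2-benzoxazol-7-yl)methyl]-4-[(6-methoxy-3,5,5-trimethyl-4-oxo-4,5-dihydro-1,2-benzoxazol-7-yl)methyl]-6-(trimethylsilyl)phenyl trifluoromethanesulfonate | FC(F)(F)S(=O)(=O)Oc1c(CC2=C(OC)C(C)(C)C(=O)c3c(CC)noc32)c(OCc2ccccc2)c(CC2=C(OC)C(C)(C)C(=O)c3c(C)noc32)c(OCc2ccccc2)c1[Si](C)(C)C | intermediate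
29 | butanoic acid | CCCC(O)=O | starting material
30 | 4,6-bis(benzyloxy)-3-[(3-ethyl-6-methoxy-5,5-dimethyl-4-oxo-4,5-dihydro-1,2-benzoxazol-7-yl)methyl]-5-[(6-methoxy-3,5,5-trimethyl-4-oxo-4,5-dihydro-1,2-benzoxazol-7-yl)methyl]-1,2-didehydrobenzene | C1#CC(CC2=C(OC)C(C)(C)C(=O)c3c(CC)noc32)=C(OCc2ccccc2)C(CC2=C(OC)C(C)(C)C(=O)c3c(C)noc32)=C1OCc1ccccc1 | intermediate (not isolated)
31 | 1-[2,4-bis(benzyloxy)-5-[(3-ethyl-6-methoxy-5,5-dimethyl-4-oxo-4,5-dihydro-1,2-benzoxazol-7-yl)methyl]-6-hydroxy-3-[(6-methoxy-3,5,5-trimethyl-4-oxo-4,5-dihydro-1,2-benzoxazol-7-yl)methyl]phenyl]butan-1-one | CCCC(=O)c1c(O)c(CC2=C(OC)C(C)(C)C(=O)c3c(CC)noc32)c(OCc2ccccc2)c(CC2=C(OC)C(C)(C)C(=O)c3c(C)noc32)c1OCc1ccccc1 | intermediate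
32 | 1-[3-{[5-(1-aminoethylidene)-2-methoxy-3,3-dimethyl-4,6-dioxocyclohex-1-en-1-yl]methyl}-5-{[5-(1-aminopropylidene)-2-methoxy-3,3-dimethyl-4,6-dioxocyclohex-1-en-1-yl]methyl}-2,4,6-trihydroxyphenyl]butan-1-one | CCCC(=O)c1c(O)c(CC2=C(OC)C(C)(C)C(=O)C(=C(N)CC)C2=O)c(O)c(CC2=C(OC)C(C)(C)C(=O)C(=C(N)C)C2=O)c1O | intermediate
33 | 1-[3-[(5-acetyl-2,4-dihydroxy-3,3-dimethyl-6-oxocyclohexa-1,4-dien-1-yl)methyl]-5-[(2,4-dihydroxy-3,3-dimethyl-6-oxo-5-propanoylcyclohexa-1,4-dien-1-yl)methyl]-2,4,6-trihydroxyphenyl]butan-1-one | CCCC(=O)c1c(O)c(CC2=C(O)C(C)(C)C(O)=C(C(C)=O)C2=O)c(O)c(CC2=C(O)C(C)(C)C(O)=C(C(=O)CC)C2=O)c1O | target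

## Step count and least certain steps

Total: 20 steps. Longest linear sequence: 12 steps (steps 9–20, from 13).

**Step 18 (key step).** The aryl anion may be protonated before the acyl shift, so that the sequence stops at the aryl butanoate. Addition may also run the other way round if the C5 arm outweighs the alkoxy bias. The enol-ether oxygen of the neighbouring wing may capture the aryne intramolecularly. Fluoride attack on the crowded silicon may be slow. The fallback sets out from 28 and returns at 31. The aryne is generated with CsF in N,N-dimethylformamide, whose carbonyl adds across the triple bond with the same polarisation (oxygen to C6, carbon to C1); aqueous work-up releases the salicylaldehyde F1. Excess n-PrMgBr at −78 °C adds to the aldehyde (the phenolate forms first; the hindered wing ketones react more slowly) to give the racemic carbinol F2. MnO2 oxidises this benzylic alcohol to ketone 31.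

**Step 15 (and its twin, step 17).** The hindered, electron-rich benzylic zinc reagent may homocouple or be protonated. Oxidative addition to the electron-rich tetrasubstituted alkenyl bromide may be slow, and insertion into the aryl triflate may compete. The fallback reverses the roles of the partners. It sets out from 6 and 21 and returns at 24: Miyaura borylation of 6 (bis(pinacolato)diboron, PdCl2(dppf), KOAc, dioxane, 80 °C) gives the alkenyl boronate F3, which is joined to chloride 21 by Suzuki–Miyaura coupling (PdCl2(dppf), K3PO4, THF/H2O, 50 °C); the silyl ether is lost on work-up. For step 17 the same switch sets out from 12 and 26 through the boronate F4 and returns at 28.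

**Step 2 (and its twin, step 6).** Methoxide released in the ring closure may cleave the non-enolisable β-dicarbonyl unit (retro-Claisen), or the lateral anion may condense between molecules. The fallback forms the two ring bonds in the opposite order. It sets out from 1 and returns at 4: esterification (MeOH, H2SO4) gives the methyl ester F5; lateral lithiation (LiN(i-Pr)2, 2 equiv, THF, −78 °C) and acylation with N-methoxy-N-methyl-2-methylpropanamide (Weinreb ketone synthesis) give the keto ester F6; its dianion (LiN(i-Pr)2, 2.2 equiv) closes the C4–C5 bond by Dieckmann-type attack of the isopropyl carbon on the ester. For step 6 the same sequence runs from 7 through the ester F7 and the keto ester F8 to 10.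

**Step 20.** Hydrolysis of the hydrogen-bonded amino-alkylidene diketones may need acid strength or temperature at which the free phloroglucinol bridges exchange through quinone methides or cyclodehydrate to xanthenes. The fallback changes the order of unmasking so that the forcing hydrolysis is done while ring A is still benzylated and the last step is neutral. It sets out from 31 and returns at 33: Mo(CO)6 in MeCN/H2O at 80 °C cleaves both N–O bonds but not the benzyl ethers and gives the bis-enaminone F9; aqueous HCl in dioxane at 70–80 °C hydrolyses enaminones and enol ethers to the dibenzyl ether F10; hydrogenolysis (H2, Pd/C, EtOAc) then gives 33.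

## Further compounds

F1 | step 18 | 2,4-bis(benzyloxy)-5-[(3-ethyl-6-methoxy-5,5-dimethyl-4-oxo-4,5-dihydro-1,2-benzoxazol-7-yl)methyl]-6-hydroxy-3-[(6-methoxy-3,5,5-trimethyl-4-oxo-4,5-dihydro-1,2-benzoxazol-7-yl)methyl]benzaldehyde | O=Cc1c(O)c(CC2=C(OC)C(C)(C)C(=O)c3c(CC)noc32)c(OCc2ccccc2)c(CC2=C(OC)C(C)(C)C(=O)c3c(C)noc32)c1OCc1ccccc1
F2 | step 18 | racemic 1-[2,4-bis(benzyloxy)-5-[(3-ethyl-6-methoxy-5,5-dimethyl-4-oxo-4,5-dihydro-1,2-benzoxazol-7-yl)methyl]-6-hydroxy-3-[(6-methoxy-3,5,5-trimethyl-4-oxo-4,5-dihydro-1,2-benzoxazol-7-yl)methyl]phenyl]butan-1-ol | CCCC(O)c1c(O)c(CC2=C(OC)C(C)(C)C(=O)c3c(CC)noc32)c(OCc2ccccc2)c(CC2=C(OC)C(C)(C)C(=O)c3c(C)noc32)c1OCc1ccccc1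
F3 | step 15 | 3-ethyl-6-methoxy-5,5-dimethyl-7-(4,4,5,5-tetramethyl-1,3,2-dioxaborolan-2-yl)-1,2-benzoxazol-4(5H)-one | CCc1noc2C(B3OC(C)(C)C(C)(C)O3)=C(OC)C(C)(C)C(=O)c12
F4 | step 17 | 6-methoxy-3,5,5-trimethyl-7-(4,4,5,5-tetramethyl-1,3,2-dioxaborolan-2-yl)-1,2-benzoxazol-4(5H)-one | Cc1noc2C(B3OC(C)(C)C(C)(C)O3)=C(OC)C(C)(C)C(=O)c12
F5 | step 2 | methyl 3-ethyl-5-methyl-1,2-oxazole-4-carboxylate | CCc1noc(C)c1C(=O)OC
F6 | step 2 | methyl 3-ethyl-5-(3-methyl-2-oxobutyl)-1,2-oxazole-4-carboxylate | CCc1noc(CC(=O)C(C)C)c1C(=O)OC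
F7 | step 6 | methyl 3,5-dimethyl-1,2-oxazole-4-carboxylate | Cc1noc(C)c1C(=O)OC
F8 | step 6 | methyl 3-methyl-5-(3-methyl-2-oxobutyl)-1,2-oxazole-4-carboxylate | Cc1noc(CC(=O)C(C)C)c1C(=O)OC
F9 | step 20 | 1-[3-{[5-(1-aminoethylidene)-2-methoxy-3,3-dimethyl-4,6-dioxocyclohex-1-en-1-yl]methyl}-5-{[5-(1-aminopropylidene)-2-methoxy-3,3-dimethyl-4,6-dioxocyclohex-1-en-1-yl]methyl}-2,4-bis(benzyloxy)-6-hydroxyphenyl]butan-1-one | CCCC(=O)c1c(O)c(CC2=C(OC)C(C)(C)C(=O)C(=C(N)CC)C2=O)c(OCc2ccccc2)c(CC2=C(OC)C(C)(C)C(=O)C(=C(N)C)C2=O)c1OCc1ccccc1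
F10 | step 20 | 1-[3-[(5-acetyl-2,4-dihydroxy-3,3-dimethyl-6-oxocyclohexa-1,4-dien-1-yl)methyl]-2,4-bis(benzyloxy)-5-[(2,4-dihydroxy-3,3-dimethyl-6-oxo-5-propanoylcyclohexa-1,4-dien-1-yl)methyl]-6-hydroxyphenyl]butan-1-one | CCCC(=O)c1c(O)c(CC2=C(O)C(C)(C)C(O)=C(C(=O)CC)C2=O)c(OCc2ccccc2)c(CC2=C(O)C(C)(C)C(O)=C(C(C)=O)C2=O)c1OCc1ccccc1
A1 | alternative 1 | 5-(benzyloxy)-4-[(methoxymethoxy)methyl]-2-{[(4-methoxybenzyl)oxy]methyl}-3-[(triisopropylsilyl)oxy]phenol | Oc1cc(OCc2ccccc2)c(COCOC)c(O[Si](C(C)C)(C(C)C)C(C)C)c1COCc3ccc(OC)cc3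
A2 | alternative 2 | 2-acetyl-3,5-dihydroxy-4,4-dimethyl-6-({2,4,6-tris(benzyloxy)-3-[(2,4-dihydroxy-3,3-dimethyl-6-oxo-5-propanoylcyclohexa-1,4-dien-1-yl)methyl]phenyl}methyl)cyclohexa-2,5-dien-1-one | CC(=O)C1=C(O)C(C)(C)C(O)=C(Cc2c(OCc3ccccc3)cc(OCc3ccccc3)c(CC3=C(O)C(C)(C)C(O)=C(C(=O)CC)C3=O)c2OCc2ccccc2)C1=O
A3 | alternative 2 | 2,2-dimethylpropanedioyl dichloride | CC(C)(C(Cl)=O)C(Cl)=O
A4 | alternative 3 | 1-[2-(benzyloxy)-4,6-dihydroxy-5-[(methoxymethoxy)methyl]-3-{[(4-methoxybenzyl)oxy]methyl}phenyl]butan-1-one | CCCC(=O)c1c(O)c(COCOC)c(O)c(COCc2ccc(OC)cc2)c1OCc1ccccc1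
A5 | alternative 3 | 1-(benzyloxy)hex-1-yn-3-one | CCCC(=O)C#COCc1ccccc1
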